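**Retrosynthetic overview**

1. Numbering as in shikimate: C1 carries the ester carbon C7, C2 is the vinyl CH, C3, C4 and C5 carry the acetate, the 2‑methylbutanoate and the 3‑methylpentanoate, C6 is the ring CH2. Enabling feature: C3 is the γ‑carbon of the C7(=O)–C1=C2 enoate and already bears the acetate, and its ring neighbour C4 is a carbinol carbon, so C3–C4 is the bond a γ‑acetoxy dienolate makes with a C4 aldehyde.
2. 18 ⇐ 16 (free 4‑OH, esterified last) ⇐ acyclic aldehyde gem‑diacetate 14: a Pd/In‑mediated reductive vinylogous aldol closes the cyclohexene (the only ring formed) at C3–C4, sets C3 and C4 from C5, leaves the acetate on O3 and restores C1=C2.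
3. 14 ⇐ α‑alkylidene lactone 6 by lactone opening to the methyl ester, O5 acylation with acid 9, acetal → gem‑diacetate exchange and oxidation at C4.
4. 6 ⇐ aldol condensation of silyl‑protected lactone 2 with glyoxal mono‑acetal 3, which adds C2 and C3.
5. 2 ⇐ (R)‑γ‑(hydroxymethyl)‑γ‑butyrolactone 1 (D‑glutamic acid series): its five carbons become C7, C1, C6, C5 and C4, its stereocentre becomes C5, and its lactone ring is opened in step 3.

Key step: step 9

Assumption: lactone 1 and the enantiopure acids 9 and 17 are taken as commercially available, and anhydrous 3 is freshly obtained from its commercial aqueous solution.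

**Route**

Step 1
Reactants: 1 (5R)-5-(hydroxymethyl)dihydrofuran-2(3H)-one
Product: 2 (5R)-5-{[(tert-butyldiphenylsilyl)oxy]methyl}dihydrofuran-2(3H)-one
Conditions: TBDPSCl, imidazole, DMF, 0 °C → rt
Reagents that add atoms: tert-butyl(chloro)diphenylsilane, CC(C)(C)[Si](Cl)(c1ccccc1)c1ccccc1
Why: Imidazole-promoted silylation of the primary alcohol should give an acid- and base-stable silyl ether that masks the future C4 oxygen until step 7, and C5 is not touched.

Step 2
Reactants: 2 (5R)-5-{[(tert-butyldiphenylsilyl)oxy]methyl}dihydrofuran-2(3H)-one; 3 2,2-dimethoxyacetaldehyde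
Product: 6 (3E,5R)-5-{[(tert-butyldiphenylsilyl)oxy]methyl}-3-(2,2-dimethoxyethylidene)dihydrofuran-2(3H)-one, via lithium aldolate 4 (not isolated), via mesylate 5 (not isolated)
Conditions: LiN(iPr)2, THF, −78 °C; 3; MsCl, −78 → 0 °C; DBU, 0 °C → rt
Reagents that add atoms: none
Why: The lithium enolate of the lactone should add to aldehyde 3 (aldol addition), the aldolate is trapped as its mesylate and DBU effects E1cB elimination to the conjugated alkylidene lactone, the E isomer being the thermodynamic one; the alkene geometry is not decisive because the C1–C2 bond can rotate in 15.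

Step 3
Reactants: 6 (3E,5R)-5-{[(tert-butyldiphenylsilyl)oxy]methyl}-3-(2,2-dimethoxyethylidene)dihydrofuran-2(3H)-one
Product: 8 methyl (E)-2-[(2R)-3-[(tert-butyldiphenylsilyl)oxy]-2-hydroxypropyl]-4,4-dimethoxybut-2-enoate, via lithium carboxylate 7 (not isolated)
Conditions: LiOH·H2O (1.05 equiv), THF/H2O, 0 °C; evaporation; MeI, DMF, 0 °C → rt
Reagents that add atoms: lithium hydroxide, [Li+].[OH-]; iodomethane, CI
Why: Saponification should open the lactone to a carboxylate that cannot reclose, and SN2 methylation of that carboxylate under neutral conditions gives the γ-hydroxy methyl ester, which is expected to relactonise only under acid or base catalysis and is used directly.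

Step 4
Reactants: 8 methyl (E)-2-[(2R)-3-[(tert-butyldiphenylsilyl)oxy]-2-hydroxypropyl]-4,4-dimethoxybut-2-enoate; 9 (3S)-3-methylpentanoic acid
Product: 10 methyl (E)-2-[(2R)-3-[(tert-butyldiphenylsilyl)oxy]-2-{[(3S)-3-methylpentanoyl]oxy}propyl]-4,4-dimethoxybut-2-enoate
Conditions: EDC·HCl, DMAP (cat.), CH2Cl2, 0 °C
Reagents that add atoms: none
Why: Steglich esterification of the secondary alcohol should install the C5 ester without breaking the C5–O bond, so C5 keeps its configuration, and the β-stereocentre of 9 cannot epimerise.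

Step 5
Reactants: 10 methyl (E)-2-[(2R)-3-[(tert-butyldiphenylsilyl)oxy]-2-{[(3S)-3-methylpentanoyl]oxy}propyl]-4,4-dimethoxybut-2-enoate
Product: 11 methyl (E)-2-[(2R)-3-[(tert-butyldiphenylsilyl)oxy]-2-{[(3S)-3-methylpentanoyl]oxy}propyl]-4-oxobut-2-enoate
Conditions: TFA/H2O, CH2Cl2, 0 °C → rt
Reagents that add atoms: water, O
Why: Acid-catalysed hydrolysis of the dimethyl acetal should give the 4-oxo-enoate, while the tert-butyldiphenylsilyl ether and the three esters tolerate dilute aqueous acid.

Step 6
Reactants: 11 methyl (E)-2-[(2R)-3-[(tert-butyldiphenylsilyl)oxy]-2-{[(3S)-3-methylpentanoyl]oxy}propyl]-4-oxobut-2-enoate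
Product: 12 methyl (E)-4,4-diacetoxy-2-[(2R)-3-[(tert-butyldiphenylsilyl)oxy]-2-{[(3S)-3-methylpentanoyl]oxy}propyl]but-2-enoate
Conditions: Ac2O, H2SO4 (cat.), 0 °C
Reagents that add atoms: acetic anhydride, CC(=O)OC(C)=O
Why: Acid-catalysed addition of acetic anhydride to the aldehyde (acylal formation) should give the allylic gem-diacetate, which protects C3 and is at the same time the ionisable group and the source of the C3 acetate for step 9.

Step 7
Reactants: 12 methyl (E)-4,4-diacetoxy-2-[(2R)-3-[(tert-butyldiphenylsilyl)oxy]-2-{[(3S)-3-methylpentanoyl]oxy}propyl]but-2-enoate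
Product: 13 methyl (E)-4,4-diacetoxy-2-[(2R)-3-hydroxy-2-{[(3S)-3-methylpentanoyl]oxy}propyl]but-2-enoate
Conditions: HF·pyridine, pyridine, THF, 0 °C → rt
Reagents that add atoms: none
Why: Fluoride cleaves the Si–O bond under buffered, slightly acidic conditions, which should leave the gem-diacetate and the esters intact and disfavour base-promoted acyl migration from O5 to the new primary hydroxyl.

Step 8
Reactants: 13 methyl (E)-4,4-diacetoxy-2-[(2R)-3-hydroxy-2-{[(3S)-3-methylpentanoyl]oxy}propyl]but-2-enoate
Product: 14 methyl (E)-4,4-diacetoxy-2-[(2R)-2-{[(3S)-3-methylpentanoyl]oxy}-3-oxopropyl]but-2-enoate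
Conditions: Dess–Martin periodinane, CH2Cl2, 0 °C → rt
Reagents that add atoms: none
Why: Dess–Martin oxidation of the primary alcohol under non-basic conditions should give the α-acyloxy aldehyde without enolisation at C5, and the crude aldehyde is used at once.

Step 9
Reactants: 14 methyl (E)-4,4-diacetoxy-2-[(2R)-2-{[(3S)-3-methylpentanoyl]oxy}-3-oxopropyl]but-2-enoate
Product: 16 methyl (3R,4S,5R)-3-acetoxy-4-hydroxy-5-{[(3S)-3-methylpentanoyl]oxy}cyclohex-1-ene-1-carboxylate, via indium dienolate 15 (not isolated)
Conditions: Pd(PPh3)4 (5 mol%), InI (1.5 equiv), THF (0.02 M, slow addition of 14), 0 °C → rt; aq. NH4Cl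
Reagents that add atoms: none
Why: Proposed new method: zerovalent palladium should ionise one acetate of the allylic gem-diacetate to a 1-acetoxy-π-allylpalladium species, monovalent indium should take over the allyl group by reductive transmetalation to give the trivalent indium γ-acetoxy dienolate 15 (C7(OIn)=C1–C2=C3–OAc, in metallotropic equilibrium with its C-bound forms), and the γ-carbon C3 of 15 should add to the tethered C4 aldehyde, which restores the C1=C2 enoate. The closest known reaction types are the Pd/InI umpolung allylation of aldehydes with allylic acetates and the indium-mediated acetoxyallylation of aldehydes with 3-bromopropenyl acetate, neither of which has been shown for an ester-substituted allylic gem-diacetate or for a closure in which all three allyl carbons enter the ring. The cyclohexene closes 6-exo-trig at the aldehyde carbon with the reacting C2=C3 bond inside the new ring (a vinylogous 6-(enolendo)-exo-trig closure), and the tether enforces γ-attack because α-attack at C1 would give a cyclobutane. C3 is controlled by the geometry of the acetoxyallyl unit: the acetoxy group should take the syn (E) position, the anti position being blocked by the C6 methylene on C1, and therefore ends on the face from which C4 is attacked. C4 is controlled by indium, which should bridge from C1 to the aldehyde oxygen in a boat-like six-membered transition state and so deliver O4 cis to the C3 acetate, while the C5 stereocentre places its acyloxy group antiperiplanar to the C4=O dipole and away from the indium bridge, which makes O4 trans to O5 and gives (3R,4S) from (5R). The step needs this facial selectivity over an open all-equatorial transition state (C3 epimer), and it needs ionisation of the gem-diacetate of 14 in preference to the allylic acetate of 16; the higher ionisation rate of gem-diacetates, a small excess of InI and high dilution are relied on for this.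

Step 10
Reactants: 16 methyl (3R,4S,5R)-3-acetoxy-4-hydroxy-5-{[(3S)-3-methylpentanoyl]oxy}cyclohex-1-ene-1-carboxylate; 17 (2R)-2-methylbutanoic acid
Product: 18 methyl (3R,4S,5R)-3-acetoxy-4-{[(2R)-2-methylbutanoyl]oxy}-5-{[(3S)-3-methylpentanoyl]oxy}cyclohex-1-ene-1-carboxylate (the target)
Conditions: EDC·HCl, DMAP (cat.), CH2Cl2, 0 °C
Reagents that add atoms: none
Why: Steglich esterification of the remaining C4 hydroxyl should complete the triester, and low temperature with only catalytic DMAP is chosen to limit acetyl migration from O3 and epimerisation of the α-stereocentre of 17.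

**Compound list**

1 | (5R)-5-(hydroxymethyl)dihydrofuran-2(3H)-one | O=C1CC[C@H](CO)O1 | starting material
2 | (5R)-5-{[(tert-butyldiphenylsilyl)oxy]methyl}dihydrofuran-2(3H)-one | O=C1CC[C@H](CO[Si](c2ccccc2)(c2ccccc2)C(C)(C)C)O1 | intermediate
3 | 2,2-dimethoxyacetaldehyde (glyoxal mono-dimethyl acetal) | COC(OC)C=O | starting material
4 | lithium aldolate of 2 with 3: lithium 1-[(5R)-5-{[(tert-butyldiphenylsilyl)oxy]methyl}-2-oxotetrahydrofuran-3-yl]-2,2-dimethoxyethan-1-olate (mixture at the two new centres) | [Li+].[O-]C(C(OC)OC)C1C[C@H](CO[Si](c2ccccc2)(c2ccccc2)C(C)(C)C)OC1=O | intermediate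
5 | methanesulfonate of the aldol adduct (mixture at the two new centres) | CS(=O)(=O)OC(C(OC)OC)C1C[C@H](CO[Si](c2ccccc2)(c2ccccc2)C(C)(C)C)OC1=O | intermediate
6 | (3E,5R)-5-{[(tert-butyldiphenylsilyl)oxy]methyl}-3-(2,2-dimethoxyethylidene)dihydrofuran-2(3H)-one | O=C1/C(=C/C(OC)OC)C[C@H](CO[Si](c2ccccc2)(c2ccccc2)C(C)(C)C)O1 | intermediate
7 | lithium (E)-2-[(2R)-3-[(tert-butyldiphenylsilyl)oxy]-2-hydroxypropyl]-4,4-dimethoxybut-2-enoate | [Li+].[O-]C(=O)/C(=C/C(OC)OC)C[C@@H](O)CO[Si](c1ccccc1)(c1ccccc1)C(C)(C)C | intermediate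
8 | methyl (E)-2-[(2R)-3-[(tert-butyldiphenylsilyl)oxy]-2-hydroxypropyl]-4,4-dimethoxybut-2-enoate | COC(=O)/C(=C/C(OC)OC)C[C@@H](O)CO[Si](c1ccccc1)(c1ccccc1)C(C)(C)C | intermediate
9 | (3S)-3-methylpentanoic acid | CC[C@H](C)CC(=O)O | starting material
10 | methyl (E)-2-[(2R)-3-[(tert-butyldiphenylsilyl)oxy]-2-{[(3S)-3-methylpentanoyl]oxy}propyl]-4,4-dimethoxybut-2-enoate | COC(=O)/C(=C/C(OC)OC)C[C@@H](OC(=O)C[C@@H](C)CC)CO[Si](c1ccccc1)(c1ccccc1)C(C)(C)C | intermediate
11 | methyl (E)-2-[(2R)-3-[(tert-butyldiphenylsilyl)oxy]-2-{[(3S)-3-methylpentanoyl]oxy}propyl]-4-oxobut-2-enoate | COC(=O)/C(=C/C=O)C[C@@H](OC(=O)C[C@@H](C)CC)CO[Si](c1ccccc1)(c1ccccc1)C(C)(C)C | intermediate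
12 | methyl (E)-4,4-diacetoxy-2-[(2R)-3-[(tert-butyldiphenylsilyl)oxy]-2-{[(3S)-3-methylpentanoyl]oxy}propyl]but-2-enoate | COC(=O)/C(=C/C(OC(C)=O)OC(C)=O)C[C@@H](OC(=O)C[C@@H](C)CC)CO[Si](c1ccccc1)(c1ccccc1)C(C)(C)C | intermediate
13 | methyl (E)-4,4-diacetoxy-2-[(2R)-3-hydroxy-2-{[(3S)-3-methylpentanoyl]oxy}propyl]but-2-enoate | COC(=O)/C(=C/C(OC(C)=O)OC(C)=O)C[C@@H](OC(=O)C[C@@H](C)CC)CO | intermediate
14 | methyl (E)-4,4-diacetoxy-2-[(2R)-2-{[(3S)-3-methylpentanoyl]oxy}-3-oxopropyl]but-2-enoate | COC(=O)/C(=C/C(OC(C)=O)OC(C)=O)C[C@@H](OC(=O)C[C@@H](C)CC)C=O | intermediate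
15 | acetato(iodo)indium (3E)-4-acetoxy-1-methoxy-2-[(2R)-2-{[(3S)-3-methylpentanoyl]oxy}-3-oxopropyl]buta-1,3-dien-1-olate (trivalent indium γ-acetoxy dienolate, drawn O-bound) | COC(O[In](I)OC(C)=O)=C(C[C@@H](OC(=O)C[C@@H](C)CC)C=O)/C=C/OC(C)=O | intermediate
16 | methyl (3R,4S,5R)-3-acetoxy-4-hydroxy-5-{[(3S)-3-methylpentanoyl]oxy}cyclohex-1-ene-1-carboxylate | CC[C@H](C)CC(=O)O[C@@H]1CC(C(=O)OC)=C[C@@H](OC(C)=O)[C@H]1O | intermediate
17 | (2R)-2-methylbutanoic acid | CC[C@@H](C)C(=O)O | starting material
18 | methyl (3R,4S,5R)-3-acetoxy-4-{[(2R)-2-methylbutanoyl]oxy}-5-{[(3S)-3-methylpentanoyl]oxy}cyclohex-1-ene-1-carboxylate | CC[C@H](C)CC(=O)O[C@@H]1CC(C(=O)OC)=C[C@@H](OC(C)=O)[C@H]1OC(=O)[C@H](C)CC | target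

**Step count and risks**

Total step count: 10. Longest linear sequence: 10 steps (1 → 18).

Steps most likely to fail:

Step 9 (bears the label "Proposed new method:"). What may go wrong: poor facial selectivity, since an open all-equatorial transition state would invert the outcome at C3 and the transition-state model is not backed by a direct precedent. Intermolecular addition, protonation or β-hydride loss of the allylindium may also outrun ring closure, and zerovalent palladium may re-ionise the allylic acetate of 16. The fallback uses known chemistry and takes the ring from the chiral pool instead of closing it. It sets out from acid 9, the only route compound it uses, and comes back to the route at 16. Methyl shikimate F1 (commercially available, or made from shikimic acid with MeOH and acid) is converted with 2,2-dimethoxypropane and catalytic TsOH into methyl 3,4-O-isopropylideneshikimate F2. Its free 5-hydroxyl is esterified with 9 (EDC·HCl, DMAP) to give methyl 3,4-O-isopropylidene-5-O-[(3S)-3-methylpentanoyl]shikimate F3. Aqueous TFA removes the acetonide to give methyl 5-O-[(3S)-3-methylpentanoyl]shikimate F4. Trimethyl orthoacetate with catalytic CSA closes the cis-3,4-diol to the cyclic orthoacetate F5 (not isolated), and aqueous acetic acid should open it to the ester on the pseudoaxial oxygen, that is the 3-O-acetate with free 4-hydroxyl, 16.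

Step 2. What may go wrong: retro-aldol fragmentation of the aldolate before it is mesylated, quenching of the enolate by hydrate or oligomer content of 3, and incomplete elimination. The fallback replaces the aldol condensation by a Horner–Wadsworth–Emmons olefination; it sets out from 2 and comes back at 6. Lactone 2 is converted with LiN(iPr)2 and ClP(O)(OEt)2 into the enol phosphate F6 (not isolated), which further LiN(iPr)2 rearranges by a 1,3-phosphoryl shift from oxygen to carbon into the α-phosphono lactone F7. Olefination of F7 with 3 (KOtBu, THF) should give 6.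

Step 6. What may go wrong: slow or reversible acylal formation on the electron-poor, hindered enal, conjugate addition of acetate, and acid-induced loss of the silyl ether. The fallback avoids the free enal; it sets out from acetal 10 and comes back at 12, and it makes no new compound (F0). The dimethyl acetal of 10 is exchanged directly for the gem-diacetate by acetolysis (Ac2O, catalytic H2SO4, 0 °C), a classical acetal-to-acylal exchange through the oxocarbenium ion, so that step 5 is skipped as well.

Further compounds

F1 | step 9 | methyl shikimate, methyl (3R,4S,5R)-3,4,5-trihydroxycyclohex-1-ene-1-carboxylate | O[C@@H]1CC(C(=O)OC)=C[C@@H](O)[C@H]1O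
F2 | step 9 | methyl 3,4-O-isopropylideneshikimate | O[C@@H]1CC(C(=O)OC)=C[C@@H](OC2(C)C)[C@H]1O2
F3 | step 9 | methyl 3,4-O-isopropylidene-5-O-[(3S)-3-methylpentanoyl]shikimate | CC[C@H](C)CC(=O)O[C@@H]1CC(C(=O)OC)=C[C@@H](OC2(C)C)[C@H]1O2
F4 | step 9 | methyl 5-O-[(3S)-3-methylpentanoyl]shikimate | CC[C@H](C)CC(=O)O[C@@H]1CC(C(=O)OC)=C[C@@H](O)[C@H]1O
F5 | step 9 | methyl 3,4-O-(1-methoxyethylidene)-5-O-[(3S)-3-methylpentanoyl]shikimate (cyclic orthoacetate) | CC[C@H](C)CC(=O)O[C@@H]1CC(C(=O)OC)=C[C@@H](OC2(C)OC)[C@H]1O2
F6 | step 2 | (5R)-5-{[(tert-butyldiphenylsilyl)oxy]methyl}-4,5-dihydrofuran-2-yl diethyl phosphate | CCOP(=O)(OCC)OC1=CC[C@H](CO[Si](c2ccccc2)(c2ccccc2)C(C)(C)C)O1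
F7 | step 2 | diethyl [(5R)-5-{[(tert-butyldiphenylsilyl)oxy]methyl}-2-oxotetrahydrofuran-3-yl]phosphonate | CCOP(=O)(OCC)C1C[C@H](CO[Si](c2ccccc2)(c2ccccc2)C(C)(C)C)OC1=O
F0 | step 6 | none | none
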